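**Retrosynthetic overview**
1. The target is the (7R,8S)-erythro 8-O-4′ neolignan (C7 = carbinol carbon, C8 = aryloxy carbon, C9 = methyl). Both benzene rings are bought, so no ring is formed; only an oxazolidinone auxiliary ring is carried and later removed.
2. Allylic alcohol ⇐ (E)-cinnamate ester ⇐ aryl bromide + ethyl acrylate (Heck, then DIBAL-H).
3. C7-(R) carbinol ⇐ C7-(S) epimer by Mitsunobu inversion; C9 methyl ⇐ CH2OTs ⇐ CH2OH ⇐ acyl oxazolidinone.
4. Key C7–C8 bond: boron syn-aldol of 3,4-dimethoxybenzaldehyde with the (R)-4-benzyloxazolidinone imide of (4-bromo-2,6-dimethoxyphenoxy)acetic acid, which fixes C8.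
5. Imide ⇐ aryloxyacetic acid ⇐ 4-bromo-2,6-dimethoxyphenol + ethyl bromoacetate.

Assumption: 4-bromo-2,6-dimethoxyphenol (1) is bought as a catalogue compound.

**Route**

Step 1
Reactants: 1 4-bromo-2,6-dimethoxyphenol; 2 ethyl bromoacetate
Product: 3 ethyl 2-(4-bromo-2,6-dimethoxyphenoxy)acetate
Conditions: K2CO3, acetone, reflux
Reagents that add atoms: none
Why: Williamson ether synthesis; the phenoxide displaces the activated primary α-bromo ester by SN2 despite the two ortho methoxy groups.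

Step 2
Reactants: 3 ethyl 2-(4-bromo-2,6-dimethoxyphenoxy)acetate
Product: 4 2-(4-bromo-2,6-dimethoxyphenoxy)acetic acid
Conditions: LiOH·H2O, THF/H2O, rt; then 1 M HCl
Reagents that add atoms: lithium hydroxide [Li+].[OH-] (its oxygen becomes the acid OH)
Why: Saponification (BAc2 ester hydrolysis) of an unhindered ethyl ester; aryl ether and aryl bromide are inert.

Step 3
Reactants: 4 2-(4-bromo-2,6-dimethoxyphenoxy)acetic acid; 5 (R)-4-benzyl-2-oxazolidinone
Product: 7 (R)-4-benzyl-3-[2-(4-bromo-2,6-dimethoxyphenoxy)acetyl]oxazolidin-2-one, via mixed pivalic anhydride 6 (not isolated)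
Conditions: PivCl, Et3N, THF, −20 °C; then LiCl, 5, −20 °C → rt
Reagents that add atoms: pivaloyl chloride CC(C)(C)C(Cl)=O (its acyl group is present in 6 only)
Why: N-acylation of the oxazolidinone through a mixed anhydride (LiCl/Et3N protocol); the auxiliary attacks the unhindered aryloxyacetyl carbonyl, not the pivaloyl one.

Step 4
Reactants: 7 (R)-4-benzyl-3-[2-(4-bromo-2,6-dimethoxyphenoxy)acetyl]oxazolidin-2-one; 8 3,4-dimethoxybenzaldehyde
Product: 11 (R)-4-benzyl-3-[(2R,3S)-2-(4-bromo-2,6-dimethoxyphenoxy)-3-(3,4-dimethoxyphenyl)-3-hydroxypropanoyl]oxazolidin-2-one, via Z-dibutylboron enolate 9 (not isolated), via dibutylboron aldolate 10 (not isolated)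
Conditions: Bu2BOTf, i-Pr2NEt, CH2Cl2, −78 → 0 °C; then 8, −78 → 0 °C; pH 7 buffer, MeOH, 30% H2O2, 0 °C
Reagents that add atoms: dibutylboron triflate CCCCB(CCCC)OS(=O)(=O)C(F)(F)F (its Bu2B group is present in 9 and 10 only)
Why: Evans syn-aldol; the Z-boron enolate reacts through a Zimmerman–Traxler chair on the face away from the benzyl group, giving the (2R,3S) syn adduct, which fixes C8 (S in the target) and gives C7 as S for inversion in step 8.

Step 5
Reactants: 11 the syn aldol adduct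
Product: 12 (1S,2S)-2-(4-bromo-2,6-dimethoxyphenoxy)-1-(3,4-dimethoxyphenyl)propane-1,3-diol
Conditions: LiBH4, MeOH (1 eq), THF, 0 °C
Reagents that add atoms: none
Why: Reductive cleavage of the N-acyl oxazolidinone by borohydride at the activated exocyclic carbonyl; no stereocentre is touched, the aryl bromide is inert and the auxiliary is recovered.

Step 6
Reactants: 12 (1S,2S)-2-(4-bromo-2,6-dimethoxyphenoxy)-1-(3,4-dimethoxyphenyl)propane-1,3-diol
Product: 13 (2S,3S)-2-(4-bromo-2,6-dimethoxyphenoxy)-3-(3,4-dimethoxyphenyl)-3-hydroxypropyl 4-methylbenzenesulfonate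
Conditions: TsCl (1.1 eq), pyridine, CH2Cl2, 0 °C
Reagents that add atoms: p-toluenesulfonyl chloride Cc1ccc(cc1)S(Cl)(=O)=O
Why: Selective sulfonylation of the primary alcohol over the hindered secondary benzylic alcohol.

Step 7
Reactants: 13 the primary tosylate
Product: 14 (1S,2S)-2-(4-bromo-2,6-dimethoxyphenoxy)-1-(3,4-dimethoxyphenyl)propan-1-ol (threo)
Conditions: LiEt3BH (3 eq), THF, 0 °C → rt; then H2O
Reagents that add atoms: none
Why: SN2 hydride displacement of a primary tosylate by Super-Hydride turns CH2OTs into the C9 methyl; the alkoxide is tied up as a borate (suppressing oxetane closure) and the aryl bromide is not reduced at this temperature.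

Step 8
Reactants: 14 (1S,2S)-2-(4-bromo-2,6-dimethoxyphenoxy)-1-(3,4-dimethoxyphenyl)propan-1-ol
Product: 15 (1R,2S)-2-(4-bromo-2,6-dimethoxyphenoxy)-1-(3,4-dimethoxyphenyl)propyl 4-nitrobenzoate
Conditions: 4-O2NC6H4CO2H, PPh3, DIAD, THF, 0 °C → rt
Reagents that add atoms: 4-nitrobenzoic acid OC(=O)c1ccc(cc1)[N+](=O)[O-]
Why: Mitsunobu reaction; SN2 attack of 4-nitrobenzoate on the alkoxyphosphonium inverts C7 from S to R, converting the threo (syn-aldol) series into the erythro series of the target.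

Step 9
Reactants: 15 the (1R,2S) 4-nitrobenzoate
Product: 16 (1R,2S)-2-(4-bromo-2,6-dimethoxyphenoxy)-1-(3,4-dimethoxyphenyl)propan-1-ol (erythro)
Conditions: K2CO3, MeOH, rt
Reagents that add atoms: none
Why: Base-catalysed transesterification (methanolysis) cleaves the activated aryl ester at the acyl carbon, so the C7 configuration is retained.

Step 10
Reactants: 16 (1R,2S)-2-(4-bromo-2,6-dimethoxyphenoxy)-1-(3,4-dimethoxyphenyl)propan-1-ol; 17 ethyl acrylate
Product: 18 ethyl (E)-3-[4-{[(1R,2S)-1-(3,4-dimethoxyphenyl)-1-hydroxypropan-2-yl]oxy}-3,5-dimethoxyphenyl]prop-2-enoate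
Conditions: Pd2(dba)3 (cat.), [(t-Bu)3PH]BF4 (cat.), Cy2NMe, dioxane, 80 °C
Reagents that add atoms: none
Why: Mizoroki–Heck reaction; the electron-rich phosphine enables oxidative addition to the electron-rich aryl bromide, and syn-insertion/syn-β-hydride elimination gives the E-cinnamate without touching the free alcohol.

Step 11
Reactants: 18 the (E)-cinnamate ester
Product: 19 (1R,2S)-1-(3,4-dimethoxyphenyl)-2-{4-[(E)-3-hydroxyprop-1-en-1-yl]-2,6-dimethoxyphenoxy}propan-1-ol (target)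
Conditions: DIBAL-H (4 eq), CH2Cl2, −78 → 0 °C; Rochelle salt work-up
Reagents that add atoms: none
Why: DIBAL-H 1,2-reduction of the α,β-unsaturated ester to the allylic alcohol keeps the E-alkene and both stereocentres; the neutral tartrate work-up protects the acid-sensitive cinnamyl alcohol.

**Compound list**
1 | 4-bromo-2,6-dimethoxyphenol | COc1cc(Br)cc(OC)c1O | starting material
2 | ethyl bromoacetate | CCOC(=O)CBr | starting material
3 | ethyl 2-(4-bromo-2,6-dimethoxyphenoxy)acetate | CCOC(=O)COc1c(OC)cc(Br)cc1OC | intermediate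
4 | 2-(4-bromo-2,6-dimethoxyphenoxy)acetic acid | OC(=O)COc1c(OC)cc(Br)cc1OC | intermediate
5 | (R)-4-benzyl-2-oxazolidinone | O=C1N[C@H](Cc2ccccc2)CO1 | starting material
6 | 2-(4-bromo-2,6-dimethoxyphenoxy)acetic pivalic anhydride | CC(C)(C)C(=O)OC(=O)COc1c(OC)cc(Br)cc1OC | intermediate (not isolated)
7 | (R)-4-benzyl-3-[2-(4-bromo-2,6-dimethoxyphenoxy)acetyl]oxazolidin-2-one | O=C(COc1c(OC)cc(Br)cc1OC)N1[C@H](Cc2ccccc2)COC1=O | intermediate
8 | 3,4-dimethoxybenzaldehyde | COc1ccc(C=O)cc1OC | starting material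
9 | (Z)-dibutylboron enolate of 7 | CCCCB(CCCC)O/C(=C\Oc1c(OC)cc(Br)cc1OC)N1[C@H](Cc2ccccc2)COC1=O | intermediate (not isolated)
10 | O-dibutylboryl aldolate of 11 | O=C([C@H](Oc1c(OC)cc(Br)cc1OC)[C@@H](OB(CCCC)CCCC)c1ccc(OC)c(OC)c1)N1[C@H](Cc2ccccc2)COC1=O | intermediate (not isolated)
11 | (R)-4-benzyl-3-[(2R,3S)-2-(4-bromo-2,6-dimethoxyphenoxy)-3-(3,4-dimethoxyphenyl)-3-hydroxypropanoyl]oxazolidin-2-one | O=C([C@H](Oc1c(OC)cc(Br)cc1OC)[C@@H](O)c1ccc(OC)c(OC)c1)N1[C@H](Cc2ccccc2)COC1=O | intermediate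
12 | (1S,2S)-2-(4-bromo-2,6-dimethoxyphenoxy)-1-(3,4-dimethoxyphenyl)propane-1,3-diol | OC[C@H](Oc1c(OC)cc(Br)cc1OC)[C@@H](O)c1ccc(OC)c(OC)c1 | intermediate
13 | (2S,3S)-2-(4-bromo-2,6-dimethoxyphenoxy)-3-(3,4-dimethoxyphenyl)-3-hydroxypropyl 4-methylbenzenesulfonate | Cc1ccc(cc1)S(=O)(=O)OC[C@H](Oc1c(OC)cc(Br)cc1OC)[C@@H](O)c1ccc(OC)c(OC)c1 | intermediate
14 | (1S,2S)-2-(4-bromo-2,6-dimethoxyphenoxy)-1-(3,4-dimethoxyphenyl)propan-1-ol | C[C@H](Oc1c(OC)cc(Br)cc1OC)[C@@H](O)c1ccc(OC)c(OC)c1 | intermediate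
15 | (1R,2S)-2-(4-bromo-2,6-dimethoxyphenoxy)-1-(3,4-dimethoxyphenyl)propyl 4-nitrobenzoate | C[C@H](Oc1c(OC)cc(Br)cc1OC)[C@H](OC(=O)c1ccc(cc1)[N+](=O)[O-])c1ccc(OC)c(OC)c1 | intermediate
16 | (1R,2S)-2-(4-bromo-2,6-dimethoxyphenoxy)-1-(3,4-dimethoxyphenyl)propan-1-ol | C[C@H](Oc1c(OC)cc(Br)cc1OC)[C@H](O)c1ccc(OC)c(OC)c1 | intermediate
17 | ethyl acrylate | C=CC(=O)OCC | starting material
18 | ethyl (E)-3-[4-{[(1R,2S)-1-(3,4-dimethoxyphenyl)-1-hydroxypropan-2-yl]oxy}-3,5-dimethoxyphenyl]prop-2-enoate | C[C@H](Oc1c(OC)cc(/C=C/C(=O)OCC)cc1OC)[C@H](O)c1ccc(OC)c(OC)c1 | intermediate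
19 | (1R,2S)-1-(3,4-dimethoxyphenyl)-2-{4-[(E)-3-hydroxyprop-1-en-1-yl]-2,6-dimethoxyphenoxy}propan-1-ol | COc1ccc([C@@H](O)[C@H](C)Oc2c(OC)cc(/C=C/CO)cc2OC)cc1OC | target

**Summary**
Total step count: 11. Longest linear sequence: 11 steps (1 → 19); compounds 2, 5, 8 and 17 are bought partners.

**Steps most likely to fail**

Step 4 (aldol). The bulky 2,6-dimethoxyaryloxy enolate and the electron-poor reactivity of 3,4-dimethoxybenzaldehyde may give low conversion or a poor diastereomer ratio. The fallback sets out from 1 and builds the C7–C8 bond by organometallic addition to a lactate-derived aldehyde. Mitsunobu etherification of 1 with methyl (R)-lactate (PPh3, DIAD, THF) gives, with inversion, methyl (S)-2-(4-bromo-2,6-dimethoxyphenoxy)propanoate F1. DIBAL-H in CH2Cl2 at −78 °C gives (S)-2-(4-bromo-2,6-dimethoxyphenoxy)propanal F2, used crude to limit racemisation. Addition of commercial 3,4-dimethoxyphenylmagnesium bromide in the presence of MgBr2·OEt2 at −78 °C (Cram-chelate control) gives the threo alcohol; the fallback comes back to the route at 14, before step 8.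

Step 8 (Mitsunobu inversion). The electron-rich benzylic carbinol may ionise, eroding the inversion, or the hindered alcohol may react sluggishly. The fallback sets out from 14 and inverts C7 by redox instead of substitution. Dess–Martin periodinane (NaHCO3, CH2Cl2) gives (S)-2-(4-bromo-2,6-dimethoxyphenoxy)-1-(3,4-dimethoxyphenyl)propan-1-one F3. Chelation-controlled reduction with Zn(BH4)2 in Et2O at −30 °C delivers hydride past the small C8–H of the O,O-chelate and gives the erythro alcohol; the fallback comes back at 16, replacing steps 8 and 9.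

Step 10 (Heck). Oxidative addition to the electron-rich, doubly meta-methoxylated aryl bromide may be slow, and the free alcohol may cause side reactions at 80 °C. The fallback sets out from 16 and installs the three-carbon chain already at the alcohol oxidation level. Suzuki–Miyaura coupling with commercial (E)-3-(tert-butyldimethylsilyloxy)prop-1-enylboronic acid pinacol ester (Pd(dppf)Cl2, K3PO4, dioxane/H2O, 85 °C) gives (1R,2S)-2-{4-[(E)-3-(tert-butyldimethylsilyloxy)prop-1-en-1-yl]-2,6-dimethoxyphenoxy}-1-(3,4-dimethoxyphenyl)propan-1-ol F4. TBAF in THF removes the silyl group; the fallback comes back at 19, bypassing step 11.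

**Further compounds**
F1 | step 4 | methyl (S)-2-(4-bromo-2,6-dimethoxyphenoxy)propanoate | C[C@H](Oc1c(OC)cc(Br)cc1OC)C(=O)OC
F2 | step 4 | (S)-2-(4-bromo-2,6-dimethoxyphenoxy)propanal | C[C@H](Oc1c(OC)cc(Br)cc1OC)C=O
F3 | step 8 | (S)-2-(4-bromo-2,6-dimethoxyphenoxy)-1-(3,4-dimethoxyphenyl)propan-1-one | C[C@H](Oc1c(OC)cc(Br)cc1OC)C(=O)c1ccc(OC)c(OC)c1
F4 | step 10 | (1R,2S)-2-{4-[(E)-3-(tert-butyldimethylsilyloxy)prop-1-en-1-yl]-2,6-dimethoxyphenoxy}-1-(3,4-dimethoxyphenyl)propan-1-ol | C[C@H](Oc1c(OC)cc(/C=C/CO[Si](C)(C)C(C)(C)C)cc1OC)[C@H](O)c1ccc(OC)c(OC)c1
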